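The earlier runs and the new flask are simulated for substances that don't exist, noise included.

Target grows along one curve in both earlier flasks, and your task is to carry that curve on to 10 h.

in all of them: substrate 0.25 M

| flask | capture agent | remark | time |
|---|---|---|---|
| south-west | 0.14 M | run made earlier |  |
| north-east | 0.51 M | run made earlier |  |
| grey | 0.250 M |  | 10 h |
| blue | 0.400 M |  | 10 h |
| red | 0.600 M |  | 10 h |

- south-west (time / h: target / %, substrate / %): 1.00: 19.2, 13.0; 2.00: 32.5, 8.1; 3.00: 39.1, 5.5; 4.00: 45.8, 3.6; 5.00: 49.1, 2.9; 6.00: 52.2, 2.4; 8.00: 56.2, 0.9
- north-east (time / h: target / %, substrate / %): 1.00: 19.3, 13.0; 2.00: 31.9, 7.5; 3.00: 39.9, 5.0; 4.00: 45.1, 3.5; 5.00: 49.1, 2.9; 6.00: 52.3, 2.5; 8.00: 55.8, 1.3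

(each reading ± 0.5 percentage points)

1. amount of target at the end, in percent of the substrate charged for grey, blue, red, in this order
2. the shape of the row from first to last (rises all the way / rises, then falls / falls all the way / falls, then rises / hardly changes)

- the earlier runs were read with a standard deviation of 0.5 percentage points
- "hardly changes" means that all values lie within two and a half points (for a concentration: within two and a half percent of the largest)

Take the south-west run in slow motion. By 1.00 h, south-west substrate has fallen to 13.0% while target reads 19.2%, so substrate goes faster than target appears, and 67.8% of the charge stands in neither peak. By 4.00 h, hardly any substrate is read in south-west, at 3.6%. Yet south-west target still gains 10 percentage points by 8.00 h, more than that substrate could supply. So in this stage south-west target is fed from material you don't see as either peak, and what matters next is how fast that feed fades.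

The two runs can be averaged: c(capture agent) differs by a factor of 3.64, yet target at 8.00 h differs by 0.4 points, with a reading scatter of 0.5 points. The mean curve reads 45.5%, 52.2% and 56.0% at 4.00 h, 6.00 h and 8.00 h, so its two-hour gains are 6.8 points and then 3.8 points. Call the share of one two-hour gain that the next one keeps the gain ratio; here it reads 0.551, a reading that carries the scatter of the peaks.

The next gain is then 2.1 points, and I reckon target at 10 h at 58.1%. To check the error of using the mean, take each run alone: south-west gives 58.7% and north-east gives 57.5%. I give grey, blue and red this one number, although red's 0.600 M lies above north-east's 0.51 M.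

The forecast gives 58%, 58% and 58%, shape hardly changes, reasoning that “rates therefore appear zero order in agent”.

The flask gives 58.1%, 58.0% and 58.0% for grey, blue and red; shape: hardly changes.

    substrate + intermediate A → side product B (k = 1.19 /M/h)
    substrate → side product A (k = 0.380 /h)
    intermediate B ⇌ intermediate D (K = 2.90, k = 0.122 /h)
    intermediate B ⇌ intermediate C (K = 0.770, k = 0.786 /h)
    intermediate A ⇌ intermediate B (K = 0.360, k = 0.391 /h)
    substrate ⇌ intermediate A (K = 2.89, k = 9.51 /h)
    substrate → decomposition product (k = 0.00138 /h)
    intermediate D + capture agent → trapped intermediate (k = 2.48 /M/h)
    intermediate A → target (k = 0.411 /h)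

Substrate, the limiting reagent, is down to 0.74% in grey with 95% of capture agent left, and the path to trapped intermediate makes no difference to grey's target. Continue the gain ratio of 0.551 without end and the gains after 8.00 h add up to a level of 60.7%; red stands at 61.6% after 100 h.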